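The free catalyst turns starting material into product by way of the catalyst intermediate, while the impurity takes free catalyst away as spent catalyst.

    free catalyst + impurity → spent catalyst (k1 = 25000 M⁻¹ s⁻¹)
    catalyst intermediate ⇌ free catalyst + product (K2 = 4.2 × 10⁻⁴ M, k2 = 130 s⁻¹)
    starting material + free catalyst ⇌ catalyst intermediate (K3 = 110 M⁻¹, k3 = 34000 M⁻¹ s⁻¹)

starting material 1.0 mM; free catalyst 0.12 mM; impurity 66 µM; time 40 s

* share of the starting material used up at 40 s
* product at 40 s, in percent of the starting material charged

- We carry one quantity: the overall constant 0.0462, which is K2 times K3, the ratio of c(product) to c(starting material) once both reversible steps stand at balance.
- It applies once balance has come, so we first ask whether that happens within 40 s. If the impurity takes its whole charge, which is less than the catalyst charge, then 54.0 µM of catalyst stays at work, free and as intermediate together. Binding by its forward rate alone, pseudo-first-order in starting material, then has a half-life of 0.378 s, far shorter than 40 s, so we reckon on thermodynamic control.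
- Our first way looks at the whole flask. Our first guess for the yield is 4.62 % of the charge, but the remaining starting material is smaller by that share, so we put this back and get 4.41 %.
- Our second way goes step by step. Balance in step 3 gives c(catalyst intermediate)/c(free catalyst) = 0.105, and balance in step 2 gives c(product) as K2 times that ratio, 44.2 µM, or 4.42 % of the charge.
- The two ways share their constants, so their agreement shows just that free catalyst cancels from the ratio of c(product) to c(starting material); whether balance comes in time rests on the half-life above.
- Conversion also counts what we reckon to sit as catalyst intermediate, 5.14 µM of starting material. Going round once more, we commit to a yield of 4.39 % and a conversion of 4.91 %.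
- The forecast gives a conversion of 4.9 % and a yield of 4.4 %, on the ground that the surviving catalyst “turns over fast enough to reach that limit within seconds”.
- The flask gives a conversion of 4.90 % and a yield of 4.39 %. In this flask, at 40.0 s, the forward half-life of starting material by binding alone, 0.42 s, and the relaxation half-life of step 2 alone, both ways together, 0.00437 s, are both short against 40 s, and the product stands at 4.39 % already after 2.00 s. The ratio of c(product) to c(starting material) in this flask reads 0.0462, beside 0.0462. The neighbour flask with 0.25 mM of starting material, where 4.42 % is what 0.0462 gives before the catalyst is counted, yields 4.39 %.

The numbers of this flask were chosen freely; what happens was integrated by code.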